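Two questions stand before you: how much Z each flask from maple to cedar holds at the end, and what shape that row takes.

| flask | Q | L | remark | time |
|---|---|---|---|---|
| noon | 0.026 M | 1.1 equiv | run made earlier |  |
| maple | 0.020 M | 1.10 equiv |  | 3.0 min |
| oak | 0.060 M | 1.10 equiv |  | 3.0 min |
| ash | 0.20 M | 1.10 equiv |  | 3.0 min |
| alder | 0.60 M | 1.10 equiv |  | 3.0 min |
| cedar | 2.0 M | 1.10 equiv |  | 3.0 min |

noon run (percent of the Q charged)

| time / s | Z / % | Q / % |
|---|---|---|
| 20.0 | 6.0 | 84.7 |
| 40.0 | 10.4 | 73.7 |
| 50.0 | 11.2 | 68.7 |
| 80.0 | 13.1 | 60.5 |
| 90.0 | 14.2 | 57.8 |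
| 120 | 14.8 | 53.0 |

(standard deviation of a reading: 0.5 percentage points)

- what was read earlier has a scatter of 0.5 percentage points, one standard deviation
- "hardly changes" means that all values lie within two and a half points (for a concentration: within two and a half percent of the largest)

1. [Z] at the end for maple, oak, ash, alder, cedar, in this order
2. the shape of the row from first to last (hardly changes / rises, then falls / falls all the way / rises all the way / falls, then rises)

Begin with a bound from above. In the noon run at 40.0 s, Z reads 10.4% while Q reads 73.7%, which gives 39.5%. Call this the Z share: Z standing per Q lost, a reading of the selectivity. At 120 s the same ratio reads 31.5%, lower, so you have no sign that the share climbs with time. If the share holds and every Q is lost, cZ reaches the share times the charged cQ: 0.00791 M for maple and 0.791 M for cedar.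

The bound from below is harder. The noon run was made at one charge, so it shows you no floor above zero for a much stronger flask. You can tighten maple, whose charge times time is 1.15 times noon's at the last reading. If the steps are bimolecular, maple should resemble that reading, which gives your own estimate of 0.00296 M. For the other flasks you keep the bracket and leave the shape open.

The forecast gives 0.0031 M, 0.01 M, 0.033 M, 0.1 M and 0.33 M, and calls the shape "rises all the way". Its cedar value lies below the ceiling, and it warns that “a concentration-dependent selectivity remains the main risk”.

The flasks give 0.00280 M, 0.00564 M, 0.00140 M, 6.03 × 10⁻⁶ M and 8.72 × 10⁻⁷ M. The shape is "rises, then falls", turning at 0.060 M.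

    Q + L ⇌ Z + D (K = 0.670, k = 7.60 M⁻¹ min⁻¹)
    Q + L → X + D (k = 12.0 M⁻¹ min⁻¹)
    L + Z → G + D (k = 0.220 M⁻¹ min⁻¹)
    L + X → G + D (k = 17.0 M⁻¹ min⁻¹)
    Z ⇌ E (K = 23.0, k = 0.0930 min⁻¹)
    L → J (k = 0.0950 min⁻¹)

Cedar ends close to the floor, far beneath its ceiling of 0.791 M. In cedar the largest single effect is the falling back of Z + D to Q + L: the cedar run without it holds 0.473 M of Z, under the ceiling, against 8.72 × 10⁻⁷ M with it. In oak the same share gives a ceiling of 0.0237 M, and oak ends at 0.00564 M, with Z standing at 15.2% of the Q lost.

All runs stem from a simulated flask from invented constants; noise was put on by code.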